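The easy entry comes first: target is the one species read, so I open the books there. I keep them on the substrate, the limiting reagent, since partner stands at 1.50 equiv.

in all of them: substrate 1.5 M; free catalyst 1.8 mol%
- oak: partner 1.5 equiv; temperature 70 °C; the very flask that is asked about, followed so far
- elm: partner 1.5 equiv; temperature 55 °C; run made earlier
- flask: partner 1.50 equiv; temperature 70 °C; time 8.0 d

- oak (time / d: target / %): 0.417: 12.1; 0.833: 15.3; 2.08: 19.8; 5.00: 19.1
- elm (time / d: target / %): 0.833: 8.5; 1.67: 12.0; 4.00: 13.8; 10.0: 15.9

(readings scatter by 0.5 percentage points)

- green: at 8.0 d raise the temperature by 25 K, then wait 15 d
- teal: change nothing and wait 15 d more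
- violet: at 8.0 d take out 90% of the target then present, then wait 15 d
- blue: at 8.0 d add free catalyst, 100% of the amount charged, then wait 15 d

- target, in percent of the substrate first charged, at 8.0 d
- the option that brings most further target ("none" if no option brings more than 2 percentage points) (green / teal / violet / blue / none)
- target present, with what was taken out counted in, in percent of the substrate first charged, after green
- target present, with what was taken out counted in, in percent of the substrate first charged, after blue

- what is taken out of target is counted as made
- the earlier runs were read with a standard deviation of 0.5 percentage points
- candidate steps: partner + free catalyst -> catalyst intermediate A; substrate + catalyst intermediate A -> catalyst intermediate B; catalyst intermediate B <-> free catalyst + target; partner + free catalyst + target -> free catalyst + over-reaction product; substrate + free catalyst -> spent catalyst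
- additions bring no volume worth counting

In oak, target reads 19.8% at 2.08 d and 19.1% at 5.00 d, a flat stretch within the scatter. I take their mean as the plateau. I read the stall as a dying catalyst, through the candidate step from substrate + free catalyst to spent catalyst. Oak's early readings then give my carried quantity, the stall half-life: the time in which the gap between target and its plateau halves. It is a reading, with the scatter of its points.

Plateau: 19.4%

Stall half-life: 0.504 d

Half-lives stood by 8.0 d: 15.9

Share of the gap left, and on my reading of the working catalyst: 0.00168%

The ledger for oak at 8.0 d then reads:

Target: 19.4%, my answer for now.

Held on the catalyst, as catalyst intermediate B or spent catalyst: no more than 1.8 mol%.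

Over-reaction product and unreacted substrate: the rest, unread.

Since 8.0 d is many stall half-lives, the books close before anyone acts. Teal and green act on a catalyst share of 0.00168%, so I keep green at 19.4%. Violet takes out target but leaves that same share working. Blue brings fresh free catalyst and opens a new account, so blue is my choice. Its round starts with target present, which the over-reaction step uses. I expect a gain under 19.4% and put no firmer figure on it.

The forecast gives 19.5%, blue, 20% after green and 32% after blue, saying “the catalyst has most likely died”.

Oak gives 19.1% at 8.0 d, 19.1% after green and 24.8% after blue, so blue is best with 5.7 percentage points, while green, teal and violet each bring 0 points.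

    partner + free catalyst → catalyst intermediate A (k = 0.850 M⁻¹ h⁻¹, Ea = 76.0 kJ mol⁻¹)
    substrate + catalyst intermediate A → catalyst intermediate B (k = 3.80 M⁻¹ h⁻¹, Ea = 80.0 kJ mol⁻¹)
    catalyst intermediate B ⇌ free catalyst + target (K = 1.90 M, k = 65.0 h⁻¹, Ea = 81.0 kJ mol⁻¹, ΔH = −49.0 kJ mol⁻¹)
    partner + free catalyst + target → free catalyst + over-reaction product (k = 2.10 M⁻² h⁻¹, Ea = 58.0 kJ mol⁻¹)
    substrate + free catalyst → spent catalyst (k = 0.0730 M⁻¹ h⁻¹, Ea = 74.0 kJ mol⁻¹)
    (constants at 70 °C)

In oak, the step from partner + free catalyst to catalyst intermediate A has done half of its turnover up to 8.0 d by 0.425 d, against my stall half-life of 0.504 d. The share of oak's catalyst still able to turn over at 8.00 d is 0.00745%, which is 13.7 halvings against my 15.9. A neighbour of oak, charged with 0.38 M of substrate at the same equivalents and loading, gives a test. If the stall half-life scales inversely with substrate, it stretches to 1.99 d. That leaves 6.17% of the catalyst working at 8.00 d, and the neighbour holds 5.80% as free catalyst and the two intermediates together.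

The numbers in the tables are simulated from invented constants.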